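**Plan**
1. Retrosynthesis first removes the two 3-methylbut-2-enoate esters and the oxirane oxygen (hydroxyl-directed epoxidation of a ring allylic alcohol), leading back to a 6-hydroxy-2-methylcyclohex-2-enone with the side chain at C5.
2. The ring is then cut at C1(carbonyl)–C2(methyl-bearing carbon) and at C3–C4(H2). C2 and C3, the two oxirane carbons, are the two carbons of a propyne unit; C1, C6, C5 and C4 are the four atoms of a strained cyclobutanone whose C1–C4 bond takes up the alkyne on nickel.
3. Forward: the side chain is made from 6-methylhept-5-en-2-one and joined to a bought four-membered ring by Negishi coupling. The cyclobutanone is desymmetrised and oxygenated, expanded to the six-membered ring in step 9, and the oxirane is closed in step 13.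
4. Stereochemistry: the side-chain carbinol comes from L-proline-catalysed aminoxylation. C5 and C6 come from chiral lithium amide deprotonation plus anti Rubottom oxidation and pass unchanged through the ring expansion. The oxirane face comes from axial hydride delivery followed by hydroxyl-directed oxygen transfer.
5. Helpers: the benzyldimethylsilyl group on the alkyne fixes its orientation and two silyl ethers mask the hydroxyls; all three are removed together by fluoride in step 10.

Key step: step 9

Assumption: in step 6 one enantiomer of lithium bis(1-phenylethyl)amide is taken to remove a proton from the α-methylene that becomes C6, by analogy with 4-substituted cyclohexanones; the route is written for whichever enantiomer does so.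

Step 1
Reactants: 1 6-methylhept-5-en-2-one
Product: 3 (R)-3-hydroxy-6-methylhept-5-en-2-one, via anilinooxy ketone 2 (not isolated)
Conditions: L-proline (20 mol %), PhNO (slow addition), ketone in excess, DMSO, rt; then CuSO4·5H2O (30 mol %), MeOH, 0 °C
Reagents that add atoms: nitrosobenzene O=Nc1ccccc1
Why: Proline-catalysed α-aminoxylation (O-selective nitroso aldol) of the more substituted enamine, in which the carboxylic acid of L-proline delivers nitrosobenzene to one enamine face and should set the (R) carbinol centre, followed by CuSO4-promoted N–O cleavage that leaves the alkene alone.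

Step 2
Reactants: 3 (R)-3-hydroxy-6-methylhept-5-en-2-one
Product: 4 (R)-3-(tert-butyldimethylsilyloxy)-6-methylhept-5-en-2-one
Conditions: t-BuMe2SiCl, imidazole, DMF, 0 °C → rt
Reagents that add atoms: tert-butylchlorodimethylsilane CC(C)(C)[Si](C)(C)Cl
Why: Standard silylation of a secondary α-hydroxy ketone, which also stops α-ketol isomerisation, without touching the stereocentre.

Step 3
Reactants: 4 (R)-3-(tert-butyldimethylsilyloxy)-6-methylhept-5-en-2-one
Product: 6 (R)-3-(tert-butyldimethylsilyloxy)-6-methylhepta-1,5-dien-2-yl trifluoromethanesulfonate, via potassium enolate 5 (not isolated)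
Conditions: KN(SiMe3)2, THF, −78 °C; then PhNTf2, −78 → 0 °C
Reagents that add atoms: N-phenylbis(trifluoromethanesulfonimide) O=S(=O)(N(c1ccccc1)S(=O)(=O)C(F)(F)F)C(F)(F)F
Why: Kinetic enolisation with a hindered amide base should remove a methyl proton and not the hindered α-siloxy methine, and O-triflation of the terminal enolate gives the 1,1-disubstituted enol triflate with the stereocentre intact.

Step 4
Reactants: 6 (R)-3-(tert-butyldimethylsilyloxy)-6-methylhepta-1,5-dien-2-yl trifluoromethanesulfonate; 7 3-bromo-1,1-dimethoxycyclobutane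
Product: 9 tert-butyl{[(R)-2-(3,3-dimethoxycyclobutyl)-6-methylhepta-1,5-dien-3-yl]oxy}dimethylsilane, via cyclobutylzinc bromide 8 (not isolated)
Conditions: Zn dust, LiCl, THF, 50 °C; then 6, Pd(OAc)2 (2 mol %), CPhos (4 mol %), THF, rt
Reagents that add atoms: none
Why: Negishi cross-coupling of a secondary alkylzinc halide and an alkenyl triflate, in which the biaryl phosphine favours reductive elimination over β-hydride elimination; the cyclobutyl carbon is not a stereocentre.

Step 5
Reactants: 9 tert-butyl{[(R)-2-(3,3-dimethoxycyclobutyl)-6-methylhepta-1,5-dien-3-yl]oxy}dimethylsilane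
Product: 10 3-[(R)-3-(tert-butyldimethylsilyloxy)-6-methylhepta-1,5-dien-2-yl]cyclobutan-1-one
Conditions: p-TsOH·H2O (10 mol %), acetone/H2O, rt
Reagents that add atoms: water O
Why: Acid-catalysed ketal hydrolysis under conditions that the secondary silyl ether and both alkenes should survive.

Step 6
Reactants: 10 3-[(R)-3-(tert-butyldimethylsilyloxy)-6-methylhepta-1,5-dien-2-yl]cyclobutan-1-one
Product: 12 (R)-3-[(R)-3-(tert-butyldimethylsilyloxy)-6-methylhepta-1,5-dien-2-yl]-1-(triethylsilyloxy)cyclobut-1-ene, via lithium enolate 11 (not isolated)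
Conditions: C2-symmetric LiN[CH(CH3)Ph]2 (from the amine and n-BuLi) of the handedness that delivers 12, Et3SiCl present from the start, THF, −100 °C
Reagents that add atoms: chlorotriethylsilane CC[Si](Cl)(CC)CC
Why: Asymmetric deprotonation of a 3-substituted cyclobutanone by a C2-symmetric chiral lithium amide with in situ silyl trapping, in which the base selects one of the two α-methylenes and so makes the ring carbon bearing the side chain a stereocentre.

Step 7
Reactants: 12 (R)-3-[(R)-3-(tert-butyldimethylsilyloxy)-6-methylhepta-1,5-dien-2-yl]-1-(triethylsilyloxy)cyclobut-1-ene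
Product: 14 (2S,3S)-3-[(R)-3-(tert-butyldimethylsilyloxy)-6-methylhepta-1,5-dien-2-yl]-2-(triethylsilyloxy)cyclobutan-1-one, via silyloxy oxirane 13 (not isolated)
Conditions: dimethyldioxirane (1.0 equiv, acetone), CH2Cl2, −78 °C → rt
Reagents that add atoms: dimethyldioxirane CC1(C)OO1
Why: Rubottom oxidation, in which the strained electron-rich enol ether should be epoxidised faster than the side-chain alkenes and on the face anti to the neighbouring side chain, the silyloxy oxirane then opening by 1,4-silyl shift to the trans α-silyloxy ketone.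

Step 8
Reactants: 15 prop-1-yn-1-ylmagnesium bromide; 16 benzylchlorodimethylsilane
Product: 17 benzyldimethyl(prop-1-yn-1-yl)silane
Conditions: THF, 0 °C → rt
Reagents that add atoms: none
Why: Substitution at silicon by an alkynyl Grignard reagent with loss of chloride.

Step 9
Reactants: 14 (2S,3S)-3-[(R)-3-(tert-butyldimethylsilyloxy)-6-methylhepta-1,5-dien-2-yl]-2-(triethylsilyloxy)cyclobutan-1-one; 17 benzyldimethyl(prop-1-yn-1-yl)silane
Product: 18 (5S,6S)-3-(benzyldimethylsilyl)-5-[(R)-3-(tert-butyldimethylsilyloxy)-6-methylhepta-1,5-dien-2-yl]-2-methyl-6-(triethylsilyloxy)cyclohex-2-en-1-one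
Conditions: Ni(cod)2 (10 mol %), PCy3 (20 mol %), 17 (1.5 equiv), toluene, 90 °C
Reagents that add atoms: none
Why: Zerovalent nickel couples the ketone carbonyl and the alkyne by oxidative cyclisation to an oxanickelacyclopentene, β-carbon elimination then cleaves the strained CH2–C(carbonyl) bond of the four-membered ring to a seven-membered nickelacycle, and C(sp3)–C(sp2) reductive elimination releases the cyclohexenone, so the carbonyl–C(methyl) and CH2–C(silyl) bonds form in one catalytic cycle. The closest known reaction type is the nickel-catalysed intermolecular insertion of internal alkynes into cyclobutanones (formal [4+2] two-carbon ring expansion), which also runs on 2-substituted azetidin-3-ones and silyl alkynes. The six-membered ring closes by reductive elimination from the seven-membered metallacycle, a ring expansion by σ-bond activation driven by release of cyclobutanone strain. No stereocentre is created: C5 and C6 come unchanged from 14 because none of their bonds is broken, so the ring configuration is that of the desymmetrised cyclobutanone. Two selectivities are needed: cleavage of the CH2–C(O) bond and not the CH(OSiEt3)–C(O) bond, secured by the preference of nickel for migration of the unhindered primary carbon, and the alkyne orientation, secured by the silyl group, which sits next to nickel in the metallacycle and so ends at C3 while the methyl-bearing carbon bonds to the carbonyl carbon. The side-chain alkenes should not compete because insertion of either would close a ring that is too strained or too large.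

Step 10
Reactants: 18 (5S,6S)-3-(benzyldimethylsilyl)-5-[(R)-3-(tert-butyldimethylsilyloxy)-6-methylhepta-1,5-dien-2-yl]-2-methyl-6-(triethylsilyloxy)cyclohex-2-en-1-one
Product: 19 (5S,6S)-6-hydroxy-5-[(R)-3-hydroxy-6-methylhepta-1,5-dien-2-yl]-2-methylcyclohex-2-en-1-one
Conditions: Bu4NF (5 equiv), THF, 0 °C → rt, NH4Cl quench
Reagents that add atoms: none
Why: Fluoride should cleave both silyl ethers and, after loss of the benzyl group from silicon, protodesilylate the carbonyl-activated alkenylsilane (fluoride-promoted protodesilylation of alkenyl benzyldimethylsilanes), without creating or changing a stereocentre.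

Step 11
Reactants: 19 (5S,6S)-6-hydroxy-5-[(R)-3-hydroxy-6-methylhepta-1,5-dien-2-yl]-2-methylcyclohex-2-en-1-one
Product: 20 (1S,6S)-3-methyl-6-[(R)-6-methyl-3-(3-methylbut-2-enoyloxy)hepta-1,5-dien-2-yl]-2-oxocyclohex-3-en-1-yl 3-methylbut-2-enoate
Conditions: 3-methylbut-2-enoyl chloride (3 equiv), pyridine, DMAP (cat.), CH2Cl2, 0 °C → rt
Reagents that add atoms: 3-methylbut-2-enoyl chloride CC(C)=CC(=O)Cl
Why: DMAP-catalysed acylation of both secondary hydroxyls, in which the weak base pyridine should avoid vinylketene formation and deconjugation of the acyl unit.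

Step 12
Reactants: 20 (1S,6S)-3-methyl-6-[(R)-6-methyl-3-(3-methylbut-2-enoyloxy)hepta-1,5-dien-2-yl]-2-oxocyclohex-3-en-1-yl 3-methylbut-2-enoate
Product: 21 (1S,2S,6S)-2-hydroxy-3-methyl-6-[(R)-6-methyl-3-(3-methylbut-2-enoyloxy)hepta-1,5-dien-2-yl]cyclohex-3-en-1-yl 3-methylbut-2-enoate
Conditions: NaBH4, CeCl3·7H2O, MeOH, −78 °C
Reagents that add atoms: none
Why: Luche 1,2-reduction, in which axial hydride delivery to the half-chair (C5 and C6 substituents both equatorial) should give the equatorial alcohol, trans to the C6 ester and cis to the C5 side chain.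

Step 13
Reactants: 21 (1S,2S,6S)-2-hydroxy-3-methyl-6-[(R)-6-methyl-3-(3-methylbut-2-enoyloxy)hepta-1,5-dien-2-yl]cyclohex-3-en-1-yl 3-methylbut-2-enoate
Product: 22 (1R,2R,3S,4S,6S)-2-hydroxy-1-methyl-4-[(R)-6-methyl-3-(3-methylbut-2-enoyloxy)hepta-1,5-dien-2-yl]-7-oxabicyclo[4.1.0]heptan-3-yl 3-methylbut-2-enoate
Conditions: VO(acac)2 (5 mol %), t-BuOOH (1.5 equiv), CH2Cl2, 0 °C → rt
Reagents that add atoms: tert-butyl hydroperoxide CC(C)(C)OO
Why: Vanadium-catalysed hydroxyl-directed epoxidation should deliver oxygen to the ring alkene syn to the allylic hydroxyl (the face cis to the side chain and trans to the C6 ester) and leave the other alkenes alone, as they lack a free allylic hydroxyl or are electron-poor.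

Step 14
Reactants: 22 (1R,2R,3S,4S,6S)-2-hydroxy-1-methyl-4-[(R)-6-methyl-3-(3-methylbut-2-enoyloxy)hepta-1,5-dien-2-yl]-7-oxabicyclo[4.1.0]heptan-3-yl 3-methylbut-2-enoate
Product: 23 (1S,3S,4S,6S)-1-methyl-4-[(R)-6-methyl-3-(3-methylbut-2-enoyloxy)hepta-1,5-dien-2-yl]-2-oxo-7-oxabicyclo[4.1.0]heptan-3-yl 3-methylbut-2-enoate (CNP0140369.1)
Conditions: Dess–Martin periodinane, NaHCO3, CH2Cl2, rt
Reagents that add atoms: none
Why: Dess–Martin oxidation of the secondary epoxy alcohol under buffered conditions should give the epoxy ketone without epimerisation at C6 or opening of the oxirane.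

**Compound list**
1 | 6-methylhept-5-en-2-one | CC(=O)CCC=C(C)C | starting material
2 | (R)-6-methyl-3-[(phenylamino)oxy]hept-5-en-2-one | CC(=O)[C@@H](CC=C(C)C)ONc1ccccc1 | intermediate
3 | (R)-3-hydroxy-6-methylhept-5-en-2-one | CC(=O)[C@@H](CC=C(C)C)O | intermediate
4 | (R)-3-(tert-butyldimethylsilyloxy)-6-methylhept-5-en-2-one | CC(=O)[C@@H](CC=C(C)C)O[Si](C)(C)C(C)(C)C | intermediate
5 | potassium (R)-3-(tert-butyldimethylsilyloxy)-6-methylhepta-1,5-dien-2-olate | C=C([O-])[C@@H](CC=C(C)C)O[Si](C)(C)C(C)(C)C.[K+] | intermediate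
6 | (R)-3-(tert-butyldimethylsilyloxy)-6-methylhepta-1,5-dien-2-yl trifluoromethanesulfonate | C=C(OS(=O)(=O)C(F)(F)F)[C@@H](CC=C(C)C)O[Si](C)(C)C(C)(C)C | intermediate
7 | 3-bromo-1,1-dimethoxycyclobutane | COC1(OC)CC(Br)C1 | starting material
8 | (3,3-dimethoxycyclobutyl)zinc bromide | COC1(OC)CC([Zn]Br)C1 | intermediate
9 | tert-butyl{[(R)-2-(3,3-dimethoxycyclobutyl)-6-methylhepta-1,5-dien-3-yl]oxy}dimethylsilane | C=C([C@@H](CC=C(C)C)O[Si](C)(C)C(C)(C)C)C1CC(OC)(OC)C1 | intermediate
10 | 3-[(R)-3-(tert-butyldimethylsilyloxy)-6-methylhepta-1,5-dien-2-yl]cyclobutan-1-one | C=C([C@@H](CC=C(C)C)O[Si](C)(C)C(C)(C)C)C1CC(=O)C1 | intermediate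
11 | lithium (R)-3-[(R)-3-(tert-butyldimethylsilyloxy)-6-methylhepta-1,5-dien-2-yl]cyclobut-1-en-1-olate | C=C([C@@H](CC=C(C)C)O[Si](C)(C)C(C)(C)C)[C@@H]1CC([O-])=C1.[Li+] | intermediate
12 | (R)-3-[(R)-3-(tert-butyldimethylsilyloxy)-6-methylhepta-1,5-dien-2-yl]-1-(triethylsilyloxy)cyclobut-1-ene | C=C([C@@H](CC=C(C)C)O[Si](C)(C)C(C)(C)C)[C@@H]1CC(O[Si](CC)(CC)CC)=C1 | intermediate
13 | 3-[(R)-3-(tert-butyldimethylsilyloxy)-6-methylhepta-1,5-dien-2-yl]-1-(triethylsilyloxy)-5-oxabicyclo[2.1.0]pentane, oxirane anti to the side chain | C=C([C@@H](CC=C(C)C)O[Si](C)(C)C(C)(C)C)[C@@H]1C[C@@]2(O[Si](CC)(CC)CC)O[C@H]21 | intermediate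
14 | (2S,3S)-3-[(R)-3-(tert-butyldimethylsilyloxy)-6-methylhepta-1,5-dien-2-yl]-2-(triethylsilyloxy)cyclobutan-1-one | C=C([C@@H](CC=C(C)C)O[Si](C)(C)C(C)(C)C)[C@@H]1CC(=O)[C@H]1O[Si](CC)(CC)CC | intermediate
15 | prop-1-yn-1-ylmagnesium bromide | CC#C[Mg]Br | starting material
16 | benzylchlorodimethylsilane | C[Si](C)(Cl)Cc1ccccc1 | starting material
17 | benzyldimethyl(prop-1-yn-1-yl)silane | CC#C[Si](C)(C)Cc1ccccc1 | intermediate
18 | (5S,6S)-3-(benzyldimethylsilyl)-5-[(R)-3-(tert-butyldimethylsilyloxy)-6-methylhepta-1,5-dien-2-yl]-2-methyl-6-(triethylsilyloxy)cyclohex-2-en-1-one | C=C([C@@H](CC=C(C)C)O[Si](C)(C)C(C)(C)C)[C@@H]1CC([Si](C)(C)Cc2ccccc2)=C(C)C(=O)[C@H]1O[Si](CC)(CC)CC | intermediate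
19 | (5S,6S)-6-hydroxy-5-[(R)-3-hydroxy-6-methylhepta-1,5-dien-2-yl]-2-methylcyclohex-2-en-1-one | C=C([C@@H](CC=C(C)C)O)[C@@H]1CC=C(C)C(=O)[C@H]1O | intermediate
20 | (1S,6S)-3-methyl-6-[(R)-6-methyl-3-(3-methylbut-2-enoyloxy)hepta-1,5-dien-2-yl]-2-oxocyclohex-3-en-1-yl 3-methylbut-2-enoate | C=C([C@@H](CC=C(C)C)OC(=O)C=C(C)C)[C@@H]1CC=C(C)C(=O)[C@H]1OC(=O)C=C(C)C | intermediate
21 | (1S,2S,6S)-2-hydroxy-3-methyl-6-[(R)-6-methyl-3-(3-methylbut-2-enoyloxy)hepta-1,5-dien-2-yl]cyclohex-3-en-1-yl 3-methylbut-2-enoate | C=C([C@@H](CC=C(C)C)OC(=O)C=C(C)C)[C@@H]1CC=C(C)[C@H](O)[C@H]1OC(=O)C=C(C)C | intermediate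
22 | (1R,2R,3S,4S,6S)-2-hydroxy-1-methyl-4-[(R)-6-methyl-3-(3-methylbut-2-enoyloxy)hepta-1,5-dien-2-yl]-7-oxabicyclo[4.1.0]heptan-3-yl 3-methylbut-2-enoate | C=C([C@@H](CC=C(C)C)OC(=O)C=C(C)C)[C@@H]1C[C@@H]2O[C@]2(C)[C@H](O)[C@H]1OC(=O)C=C(C)C | intermediate
23 | (1S,3S,4S,6S)-1-methyl-4-[(R)-6-methyl-3-(3-methylbut-2-enoyloxy)hepta-1,5-dien-2-yl]-2-oxo-7-oxabicyclo[4.1.0]heptan-3-yl 3-methylbut-2-enoate (CNP0140369.1) | C=C([C@@H](CC=C(C)C)OC(=O)C=C(C)C)[C@@H]1C[C@@H]2O[C@]2(C)C(=O)[C@H]1OC(=O)C=C(C)C | target

**Totals**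
Total step count: 14.
Longest linear sequence: 13 steps (steps 1 to 7 and 9 to 14, from 6-methylhept-5-en-2-one); step 8 is a one-step side branch.

**Steps most likely to fail**

Step 9. What may go wrong: loss of regiocontrol in the C–C cleavage (β-carbon elimination on the oxygen-bearing side of the ketone) or consumption of the α-siloxy ketone by nickel without ring expansion. The fallback sets out from 10 and comes back at 18: the ring is expanded before the C6 oxygen is introduced. Ketone 10, a 3-monosubstituted cyclobutanone of the kind for which the nickel-catalysed insertion was developed, is treated with 17 under the conditions of step 9. This should give (S)-3-(benzyldimethylsilyl)-5-[(R)-3-(tert-butyldimethylsilyloxy)-6-methylhepta-1,5-dien-2-yl]-2-methylcyclohex-2-en-1-one F1 together with its (5R) epimer F2. The two are diastereomers because of the side-chain centre and are separated by chromatography; control of C5 by the catalyst is given up. F1 is deprotonated at C6 with LiN(iPr)2 in THF at −78 °C to the lithium dienolate F3. Hydroxylation with 2-(phenylsulfonyl)-3-phenyloxaziridine, anti to the C5 substituent, should give the (5S,6S)-6-hydroxy enone F4. Et3SiCl and imidazole then return 18.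

Step 6. What may go wrong: poor discrimination between the two α-methylenes by the chiral base, the resident side-chain centre making one pairing mismatched. The fallback sets out from 10 and comes back at 14: the resident centre is used for separation instead of reagent control. Ketone 10 is enolised without selectivity by LiN(iPr)2 and Et3SiCl, which gives 11 and 12 together with the ring-epimeric lithium enolate F5 and the ring-epimeric enol ether F6. The mixture is oxidised as in step 7, so that F6 passes through the silyloxy oxirane F7 to the (2R,3R)-silyloxy ketone F8 while 12 gives 14. Ketones 14 and F8 are diastereomers and are separated by chromatography.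

Step 7. What may go wrong: loss of chemoselectivity, the dioxirane also epoxidising the trisubstituted side-chain alkene. The fallback sets out from 12 and comes back at 14: the oxygen is put on an enolate by an oxidant that leaves isolated alkenes alone. MeLi in THF at 0 °C cleaves the Si–O bond of 12 and regenerates lithium enolate 11. At −78 °C, 2-(phenylsulfonyl)-3-phenyloxaziridine should hydroxylate 11 anti to the side chain to give (2S,3S)-3-[(R)-3-(tert-butyldimethylsilyloxy)-6-methylhepta-1,5-dien-2-yl]-2-hydroxycyclobutan-1-one F9. Et3SiCl and imidazole then give 14.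

**Further compounds**
F1 | step 9 | (S)-3-(benzyldimethylsilyl)-5-[(R)-3-(tert-butyldimethylsilyloxy)-6-methylhepta-1,5-dien-2-yl]-2-methylcyclohex-2-en-1-one | C=C([C@@H](CC=C(C)C)O[Si](C)(C)C(C)(C)C)[C@@H]1CC([Si](C)(C)Cc2ccccc2)=C(C)C(=O)C1
F2 | step 9 | (R)-3-(benzyldimethylsilyl)-5-[(R)-3-(tert-butyldimethylsilyloxy)-6-methylhepta-1,5-dien-2-yl]-2-methylcyclohex-2-en-1-one | C=C([C@@H](CC=C(C)C)O[Si](C)(C)C(C)(C)C)[C@H]1CC([Si](C)(C)Cc2ccccc2)=C(C)C(=O)C1
F3 | step 9 | lithium (R)-3-(benzyldimethylsilyl)-5-[(R)-3-(tert-butyldimethylsilyloxy)-6-methylhepta-1,5-dien-2-yl]-2-methylcyclohexa-2,6-dien-1-olate | C=C([C@@H](CC=C(C)C)O[Si](C)(C)C(C)(C)C)[C@@H]1CC([Si](C)(C)Cc2ccccc2)=C(C)C([O-])=C1.[Li+]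
F4 | step 9 | (5S,6S)-3-(benzyldimethylsilyl)-5-[(R)-3-(tert-butyldimethylsilyloxy)-6-methylhepta-1,5-dien-2-yl]-6-hydroxy-2-methylcyclohex-2-en-1-one | C=C([C@@H](CC=C(C)C)O[Si](C)(C)C(C)(C)C)[C@@H]1CC([Si](C)(C)Cc2ccccc2)=C(C)C(=O)[C@H]1O
F5 | step 6 | lithium (S)-3-[(R)-3-(tert-butyldimethylsilyloxy)-6-methylhepta-1,5-dien-2-yl]cyclobut-1-en-1-olate | C=C([C@@H](CC=C(C)C)O[Si](C)(C)C(C)(C)C)[C@H]1CC([O-])=C1.[Li+]
F6 | step 6 | (S)-3-[(R)-3-(tert-butyldimethylsilyloxy)-6-methylhepta-1,5-dien-2-yl]-1-(triethylsilyloxy)cyclobut-1-ene | C=C([C@@H](CC=C(C)C)O[Si](C)(C)C(C)(C)C)[C@H]1CC(O[Si](CC)(CC)CC)=C1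
F7 | step 6 | ring-enantiomeric 3-[(R)-3-(tert-butyldimethylsilyloxy)-6-methylhepta-1,5-dien-2-yl]-1-(triethylsilyloxy)-5-oxabicyclo[2.1.0]pentane, oxirane anti to the side chain | C=C([C@@H](CC=C(C)C)O[Si](C)(C)C(C)(C)C)[C@H]1C[C@]2(O[Si](CC)(CC)CC)O[C@@H]21
F8 | step 6 | (2R,3R)-3-[(R)-3-(tert-butyldimethylsilyloxy)-6-methylhepta-1,5-dien-2-yl]-2-(triethylsilyloxy)cyclobutan-1-one | C=C([C@@H](CC=C(C)C)O[Si](C)(C)C(C)(C)C)[C@H]1CC(=O)[C@@H]1O[Si](CC)(CC)CC
F9 | step 7 | (2S,3S)-3-[(R)-3-(tert-butyldimethylsilyloxy)-6-methylhepta-1,5-dien-2-yl]-2-hydroxycyclobutan-1-one | C=C([C@@H](CC=C(C)C)O[Si](C)(C)C(C)(C)C)[C@@H]1CC(=O)[C@H]1O
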